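(The readings come from a simulation with constants of no real substance, and the scatter is random.)

An easy step first: for each earlier run I multiply the charge of E by the time, call this the exposure, and ask whether L, which E makes from J and which then falls again, follows exposure (Selwyn's test).

the same everywhere: J 0.051 M
- south-west: E 34 µM; run made earlier
- south-east: E 76 µM; run made earlier
- flask: E 51 µM; time 1.5 h

| run | time / min | L / % |
|---|---|---|
| south-west | 1.50 | 8.8 |
| south-west | 4.00 | 16.2 |
| south-west | 12.0 | 20.6 |
| south-west | 30.0 | 17.9 |
| south-west | 80.0 | 14.3 |
| south-east | 1.50 | 14.9 |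
| south-east | 4.00 | 23.6 |
| south-east | 12.0 | 16.1 |
| south-east | 30.0 | 7.1 |
| south-east | 80.0 | 4.0 |

(scatter of a reading: 1 percentage point)

1. when, up to 1.5 h, the flask holds most L
2. the amount of L, in percent of the J charged, at that time

Early on it roughly does: south-west at 4.00 min and south-east at 1.50 min differ in exposure by a factor 1.19 and read 16.2% and 14.9%. Late on it seems not to: south-west at 80.0 min has 2.98 times the exposure of south-east at 12.0 min, yet reads 14.3% against 16.1%.

I clear this up by supposing that E dies away exponentially, with one lifetime τ in both runs, so that exposure grows towards a ceiling, the charge of E times τ. I take those two readings as one point of a single curve, with south-west at its ceiling. South-east counted as undamaged gives τ = 26.8 min. Putting that loss back into south-east gives the catalyst lifetime τ = 21.6 min.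

South-east reads highest at 4.00 min, 23.6%. Matching that exposure in this flask gives 5.96 min by plain scaling and 6.27 min with τ, and I expect a height near that reading, which carries a scatter of 1 percentage point.

The forecast says 0.1 h and 22.5%, noting “formation scales about with E”. The flask gives 0.115 h and 21.5%.

    J + E ⇌ L + E, rate k1*[J]*[E] forward; the back reaction follows from the equilibrium constant (K = 1.09, k = 33.4 M⁻¹ s⁻¹)
    L + E ⇌ G + E, rate k2*[E]*[L] forward; the back reaction follows from the equilibrium constant (K = 16.0, k = 42.4 M⁻¹ s⁻¹)
    G ⇌ Q (K = 0.720, k = 0.0172 s⁻¹)
    Q + E ⇌ J + E, rate k4*[E]*[Q] forward; the back reaction follows from the equilibrium constant (k = 1.29 M⁻¹ s⁻¹)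
    E + L → Z (k = 0.0777 M⁻¹ s⁻¹)

At that time this flask holds 76.8% of its E, a lifetime of 26.0 min against my 21.6 min. A neighbour flask is like this one but charged with 0.20 M of J. Scaling τ inversely with the charge of J gives 5.51 min, and its exposure ceiling is then 1.01 times the exposure at my peak. At 1.50 h the neighbour flask holds 0% of its E and 43.5% of its charged J, with L at 21.5%.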